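## Retrosynthetic overview

1. Target 20 ⇐ resorcinol 19: the hydroxyquinone is made last, by oxidising the single free aromatic C–H (para to an OH) with (KSO3)2NO.
2. 19 ⇐ bridged silaketal 17: one operation opens the O–Si–O bridge to the ring ketone and the carbinol and frees both phenols; 17 ⇐ aldehyde 15 (CHO → CH3).
3. Key step, 15 ⇐ acyclic trienal 14: a silicon-tethered type 2 intramolecular Diels–Alder reaction closes the cyclohexene ring and the eight-membered O–Si–O bridge ring together and sets the three ring stereocentres from the carbinol centre.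
4. 14 ⇐ hydroxy enal 11 + pent-1-en-3-one + i-Pr2Si(OTf)2; 11 ⇐ aryl enal 8 + prenal dienol silane 10 (asymmetric vinylogous Mukaiyama aldol sets the carbinol).
5. 8 ⇐ orcinol (chlorination, MOM ethers, ortho-lithiation/allylation, cross-metathesis). Ring order: arene bought; cyclohexene + bridge ring together; bridge ring opened; arene oxidised to the quinone.

Assumption: the oxazaborolidinone from N-tosyl-D-tryptophan is taken to deliver the dienolate to the face of aldehyde 8 that gives the (5S) alcohol; if the sense is the reverse, the L-tryptophan reagent is used and nothing else changes.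

## Route

Step 1
Reactants: 1 orcinol (5-methylbenzene-1,3-diol)
Product: 2 4-chloro-5-methylbenzene-1,3-diol
Conditions: SO2Cl2 (1.0 equiv), Et2O, 0 °C to rt
Reagents that add atoms: sulfuryl chloride, O=S(=O)(Cl)Cl
Why: Electrophilic aromatic chlorination of the activated ring goes mainly to C4 (ortho to one OH, para to the other), and the 2-chloro and dichloro by-products are removed by crystallisation.

Step 2
Reactants: 2 4-chloro-5-methylbenzene-1,3-diol
Product: 3 2-chloro-1,5-bis(methoxymethoxy)-3-methylbenzene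
Conditions: MOMCl (2.5 equiv), i-Pr2NEt (3 equiv), CH2Cl2, 0 °C to rt
Reagents that add atoms: chloromethyl methyl ether, COCCl
Why: O-alkylation of both phenols (Williamson-type acetal formation) gives base-stable ethers that direct the next lithiation.

Step 3
Reactants: 3 2-chloro-1,5-bis(methoxymethoxy)-3-methylbenzene; 4 allyl bromide (3-bromoprop-1-ene)
Product: 6 2-allyl-4-chloro-1,3-bis(methoxymethoxy)-5-methylbenzene, via aryllithium 5 (not isolated)
Conditions: n-BuLi (1.1 equiv), THF, 0 °C, 1 h; CuI (10 mol %), then 4 (1.3 equiv), −78 °C to rt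
Reagents that add atoms: none
Why: Directed ortho-metalation at the only C–H flanked by two OMOM groups (there is no H ortho to Cl, so no aryne), followed by copper-catalysed SN2 allylation of the aryllithium.

Step 4
Reactants: 6 2-allyl-4-chloro-1,3-bis(methoxymethoxy)-5-methylbenzene; 7 methacrolein (2-methylprop-2-enal)
Product: 8 (2E)-4-[3-chloro-2,6-bis(methoxymethoxy)-4-methylphenyl]-2-methylbut-2-enal
Conditions: second-generation Hoveyda–Grubbs catalyst, (H2IMes)Cl2Ru(=CH-C6H4-2-O-i-Pr) (5 mol %), 7 (5 equiv), CH2Cl2, 40 °C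
Reagents that add atoms: none
Why: Olefin cross-metathesis of a terminal alkene with methacrolein gives the trisubstituted 2-methyl-2-enal as the thermodynamically favoured (E) isomer, with CHO trans to the benzylic CH2.

Step 5
Reactants: 9 prenal (3-methylbut-2-enal)
Product: 10 tert-butyl(dimethyl){[(1E)-3-methylbuta-1,3-dien-1-yl]oxy}silane
Conditions: TBSOTf (1.1 equiv), Et3N (1.5 equiv), Et2O, 0 °C
Reagents that add atoms: tert-butyldimethylsilyl trifluoromethanesulfonate, CC(C)(C)[Si](C)(C)OS(=O)(=O)C(F)(F)F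
Why: Soft enolisation (O-silylation of the enal, then γ-deprotonation by the amine) gives the (1E)-dienol silyl ether.

Step 6
Reactants: 8 (2E)-4-[3-chloro-2,6-bis(methoxymethoxy)-4-methylphenyl]-2-methylbut-2-enal; 10 tert-butyl(dimethyl){[(1E)-3-methylbuta-1,3-dien-1-yl]oxy}silane
Product: 11 (2E,5S,6E)-8-[3-chloro-2,6-bis(methoxymethoxy)-4-methylphenyl]-5-hydroxy-3,6-dimethylocta-2,6-dienal
Conditions: B-phenyl oxazaborolidinone made in situ from N-tosyl-D-tryptophan and PhBCl2 (1.0 equiv), i-PrOH (1.1 equiv), 10 (1.5 equiv), EtCN, −78 °C; aq NaHCO3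
Reagents that add atoms: none
Why: Enantioselective vinylogous Mukaiyama aldol addition: the chiral boron Lewis acid binds the more electrophilic α-methyl enal 8, the dienol silane attacks through its γ-carbon on the unshielded face to set (5S), and the new enal forms as the (2E) isomer.

Step 7
Reactants: 11 (2E,5S,6E)-8-[3-chloro-2,6-bis(methoxymethoxy)-4-methylphenyl]-5-hydroxy-3,6-dimethylocta-2,6-dienal; 12 pent-1-en-3-one (ethyl vinyl ketone)
Product: 14 (2E,5S,6E)-8-[3-chloro-2,6-bis(methoxymethoxy)-4-methylphenyl]-3,6-dimethyl-5-({[(3Z)-penta-1,3-dien-3-yloxy]di(propan-2-yl)silyl}oxy)octa-2,6-dienal, via dienoxysilyl triflate 13 (not isolated)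
Conditions: i-Pr2Si(OTf)2 (1.2 equiv), 12 (1.2 equiv), Et3N (1.3 equiv), CH2Cl2, −78 °C; then 11 (1.0 equiv), 2,6-lutidine (2 equiv), −78 to 0 °C; filtration through Et3N-deactivated Al2O3, used at once
Reagents that add atoms: diisopropylsilyl bis(trifluoromethanesulfonate), CC(C)[Si](C(C)C)(OS(=O)(=O)C(F)(F)F)OS(=O)(=O)C(F)(F)F
Why: Silyl triflate/amine soft enolisation of the ethyl ketone gives the (Z)-silyl dienol ether (methyl trans to the vinyl group), and the remaining Si–OTf bond then silylates the secondary alcohol to give the mixed silaketal; any (E)-enol ether has its methyl inside the diene and does not cyclise in step 8.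

Step 8
Reactants: 14 (2E,5S,6E)-8-[3-chloro-2,6-bis(methoxymethoxy)-4-methylphenyl]-3,6-dimethyl-5-({[(3Z)-penta-1,3-dien-3-yloxy]di(propan-2-yl)silyl}oxy)octa-2,6-dienal
Product: 15 (5S)-5-{(2E)-4-[3-chloro-2,6-bis(methoxymethoxy)-4-methylphenyl]but-2-en-2-yl}-7,11-dimethyl-3,3-di(propan-2-yl)-2,4-dioxa-3-silabicyclo[5.3.1]undec-1(10)-ene-8-carbaldehyde (on the cyclohexene ring the C8 formyl is cis to the C7 methyl and the C11 methyl is cis to the C6 arm of C7)
Conditions: Me2AlCl (1.5 equiv), CH2Cl2 (0.01 M), −78 to −20 °C; aq KNaC4H4O6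
Reagents that add atoms: none
Why: Proposed new method: a silaketal-tethered type 2 intramolecular Diels–Alder reaction in which Me2AlCl lowers the LUMO of the enal, its β-carbon bonds to the nucleophilic CH(CH3) terminus of the 2-silyloxydiene (electronically matched and enforced by the bridge), and the cyclohexene and the eight-membered O–Si–O ring close together; the bridge arm must lie endo, so the methyl of the (Z)-enol ether ends cis to it and the formyl of the (E)-enal trans to it (the relative configuration of C2, C3, C4 of the target ring), while the (S)-carbinol is expected to expose the face of the β-carbon that gives (3S) because the tether conformer with C–H, not the alkenyl arm, eclipsing the O–Si(i-Pr)2 bond is favoured, and this sense of 1,3-induction is the untested point; the closest known reaction type is the silicon-tethered type 2 intramolecular Diels–Alder route to bridgehead-alkene bicycles.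

Step 9
Reactants: 15 (5S)-5-{(2E)-4-[3-chloro-2,6-bis(methoxymethoxy)-4-methylphenyl]but-2-en-2-yl}-7,11-dimethyl-3,3-di(propan-2-yl)-2,4-dioxa-3-silabicyclo[5.3.1]undec-1(10)-ene-8-carbaldehyde
Product: 17 (5S)-5-{(2E)-4-[3-chloro-2,6-bis(methoxymethoxy)-4-methylphenyl]but-2-en-2-yl}-7,8,11-trimethyl-3,3-di(propan-2-yl)-2,4-dioxa-3-silabicyclo[5.3.1]undec-1(10)-ene, via tosylhydrazone 16 (not isolated)
Conditions: TsNHNH2 (1.05 equiv), THF, 4 Å MS, rt; then catecholborane (2 equiv), CHCl3, 0 °C; NaOAc·3H2O, 50 °C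
Reagents that add atoms: none
Why: Reductive deoxygenation of the aldehyde through its tosylhydrazone (hydride addition to C=N, then loss of sulfinate and N2 from the diazene) turns CHO into CH3 without touching C8–H, so the configuration from step 8 is kept, and the bridgehead silyl enol ether masks the future ketone.

Step 10
Reactants: 17 (5S)-5-{(2E)-4-[3-chloro-2,6-bis(methoxymethoxy)-4-methylphenyl]but-2-en-2-yl}-7,8,11-trimethyl-3,3-di(propan-2-yl)-2,4-dioxa-3-silabicyclo[5.3.1]undec-1(10)-ene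
Product: 19 (2S,3S,4R)-3-[(2S,3E)-5-(3-chloro-2,6-dihydroxy-4-methylphenyl)-2-hydroxy-3-methylpent-3-en-1-yl]-2,3,4-trimethylcyclohexan-1-one, via bis(trimethylsilyl) ether 18 (not isolated)
Conditions: TMSOTf (4 equiv), 2,2′-bipyridyl (6 equiv), MeCN, 0 °C; then HF·pyridine, THF, 0 °C to rt; pH 7 buffer
Reagents that add atoms: none
Why: Silyl triflate/bipyridyl acetal exchange converts the aryl MOM ethers into aryl TMS ethers without protic acid, and fluoride then cleaves every Si–O bond, releasing the phenols, the (S)-carbinol and the enol, which protonates at C6 (a CH2), so C2 next to the new ketone is never enolised.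

Step 11
Reactants: 19 (2S,3S,4R)-3-[(2S,3E)-5-(3-chloro-2,6-dihydroxy-4-methylphenyl)-2-hydroxy-3-methylpent-3-en-1-yl]-2,3,4-trimethylcyclohexan-1-one
Product: 20 2-chloro-5-hydroxy-6-{(2E,4S)-4-hydroxy-3-methyl-5-[(1S,2S,6R)-1,2,6-trimethyl-3-oxocyclohexyl]pent-2-en-1-yl}-3-methylcyclohexa-2,5-diene-1,4-dione (CNP0469571.2)
Conditions: (KSO3)2NO (2.5 equiv), KH2PO4 buffer (pH 6), acetone/H2O, 0 °C to rt
Reagents that add atoms: potassium nitrosodisulfonate, [K+].[K+].[O]N(S(=O)(=O)[O-])S(=O)(=O)[O-]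
Why: Teuber oxidation: the phenoxyl radical is trapped by a second nitroxyl at the only free ring position (para to the OH next to C–Cl), and loss of imidodisulfonate gives the 2-hydroxy-1,4-benzoquinone, while alcohol, ketone and alkene are untouched under near-neutral conditions.

## Compound list

1 | orcinol (5-methylbenzene-1,3-diol) | Cc1cc(O)cc(O)c1 | starting material
2 | 4-chloro-5-methylbenzene-1,3-diol | Cc1cc(O)cc(O)c1Cl | intermediate
3 | 2-chloro-1,5-bis(methoxymethoxy)-3-methylbenzene | Cc1cc(OCOC)cc(OCOC)c1Cl | intermediate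
4 | allyl bromide | C=CCBr | starting material
5 | [3-chloro-2,6-bis(methoxymethoxy)-4-methylphenyl]lithium | Cc1cc(OCOC)c([Li])c(OCOC)c1Cl | intermediate
6 | 2-allyl-4-chloro-1,3-bis(methoxymethoxy)-5-methylbenzene | Cc1cc(OCOC)c(CC=C)c(OCOC)c1Cl | intermediate
7 | methacrolein | C=C(C)C=O | starting material
8 | (2E)-4-[3-chloro-2,6-bis(methoxymethoxy)-4-methylphenyl]-2-methylbut-2-enal | Cc1cc(OCOC)c(C/C=C(\C)C=O)c(OCOC)c1Cl | intermediate
9 | prenal (3-methylbut-2-enal) | CC(C)=CC=O | starting material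
10 | tert-butyl(dimethyl){[(1E)-3-methylbuta-1,3-dien-1-yl]oxy}silane | C=C(C)/C=C/O[Si](C)(C)C(C)(C)C | intermediate
11 | (2E,5S,6E)-8-[3-chloro-2,6-bis(methoxymethoxy)-4-methylphenyl]-5-hydroxy-3,6-dimethylocta-2,6-dienal | Cc1cc(OCOC)c(C/C=C(\C)[C@@H](O)C/C(C)=C/C=O)c(OCOC)c1Cl | intermediate
12 | pent-1-en-3-one (ethyl vinyl ketone) | CCC(=O)C=C | starting material
13 | [(3Z)-penta-1,3-dien-3-yloxy]di(propan-2-yl)silyl trifluoromethanesulfonate | C/C=C(\O[Si](C(C)C)(C(C)C)OS(=O)(=O)C(F)(F)F)C=C | intermediate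
14 | (2E,5S,6E)-8-aryl-3,6-dimethyl-5-({[(3Z)-penta-1,3-dien-3-yloxy]di(propan-2-yl)silyl}oxy)octa-2,6-dienal, aryl = 3-chloro-2,6-bis(methoxymethoxy)-4-methylphenyl | Cc1cc(OCOC)c(C/C=C(\C)[C@@H](O[Si](C(C)C)(C(C)C)O/C(C=C)=C\C)C/C(C)=C/C=O)c(OCOC)c1Cl | intermediate
15 | (5S)-5-[(2E)-4-arylbut-2-en-2-yl]-7,11-dimethyl-3,3-di(propan-2-yl)-2,4-dioxa-3-silabicyclo[5.3.1]undec-1(10)-ene-8-carbaldehyde, ring centres as in the SMILES | Cc1cc(OCOC)c(C/C=C(\C)[C@@H]2C[C@@]3(C)[C@H](C=O)CC=C(O[Si](C(C)C)(C(C)C)O2)[C@H]3C)c(OCOC)c1Cl | intermediate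
16 | N-tosylhydrazone of 15 (CH=N–NHTs at C8) | Cc1cc(OCOC)c(C/C=C(\C)[C@@H]2C[C@@]3(C)[C@H](C=NNS(=O)(=O)c4ccc(C)cc4)CC=C(O[Si](C(C)C)(C(C)C)O2)[C@H]3C)c(OCOC)c1Cl | intermediate
17 | (5S)-5-[(2E)-4-arylbut-2-en-2-yl]-7,8,11-trimethyl-3,3-di(propan-2-yl)-2,4-dioxa-3-silabicyclo[5.3.1]undec-1(10)-ene | Cc1cc(OCOC)c(C/C=C(\C)[C@@H]2C[C@@]3(C)[C@H](C)CC=C(O[Si](C(C)C)(C(C)C)O2)[C@H]3C)c(OCOC)c1Cl | intermediate
18 | analogue of 17 with both OMOM groups replaced by OSiMe3 | Cc1cc(O[Si](C)(C)C)c(C/C=C(\C)[C@@H]2C[C@@]3(C)[C@H](C)CC=C(O[Si](C(C)C)(C(C)C)O2)[C@H]3C)c(O[Si](C)(C)C)c1Cl | intermediate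
19 | (2S,3S,4R)-3-[(2S,3E)-5-(3-chloro-2,6-dihydroxy-4-methylphenyl)-2-hydroxy-3-methylpent-3-en-1-yl]-2,3,4-trimethylcyclohexan-1-one | Cc1cc(O)c(C/C=C(\C)[C@@H](O)C[C@@]2(C)[C@H](C)CCC(=O)[C@H]2C)c(O)c1Cl | intermediate
20 | 2-chloro-5-hydroxy-6-{(2E,4S)-4-hydroxy-3-methyl-5-[(1S,2S,6R)-1,2,6-trimethyl-3-oxocyclohexyl]pent-2-en-1-yl}-3-methylcyclohexa-2,5-diene-1,4-dione | CC1=C(Cl)C(=O)C(C/C=C(\C)[C@@H](O)C[C@@]2(C)[C@H](C)CCC(=O)[C@H]2C)=C(O)C1=O | target

## Step count and risks

Total steps: 11. Longest linear sequence: 10 (steps 1–4 and 6–11; step 5 is a one-step branch).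

**Most likely to fail, first: step 8.** The enal is β,β-disubstituted, and the direction in which the carbinol centre steers the diene is not established. My own conformational analysis does not settle it: the alkenyl arm clashes either with the i-Pr2Si group or with the two ring methyls, and the two cases lead to opposite ring configurations. If the (5S) substrate gives the adduct with the antipodal ring, the carbinol is used in the opposite configuration (then the matched one) and inverted afterwards. This fallback sets out from 8 and comes back at 19. The aldol of step 6 run with the N-tosyl-L-tryptophan reagent gives the (5R)-hydroxy enal F1. The conditions of step 7 give its silaketal F2. Cyclisation as in step 8 gives the (5R)-cycloadduct F3, which has the ring configuration of 15. TsNHNH2 gives the tosylhydrazone F4 and catecholborane the methyl compound F5. HF·pyridine alone opens the bridge to the (R)-keto-alcohol F6 with both MOM ethers in place. A Mitsunobu reaction (HCO2H, PPh3, DIAD, THF, 0 °C) inverts the carbinol to the (S)-formate F7. ZnBr2/n-PrSH (CH2Cl2, 0 °C) removes the MOM groups to give the resorcinol formate F8, and NaHCO3 in MeOH takes off the formate to reach 19.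

**Second: step 6.** Aldehyde-derived dienol silanes are weak nucleophiles, and γ-selectivity and ee with an enal acceptor are uncertain. The fallback moves to the ester oxidation level under Lewis-base catalysis; it sets out from 8 and comes back at 11. Methyl 3-methylbut-2-enoate is converted with LiN(i-Pr)2 and TBSCl into the silyl ketene acetal F9. SiCl4 with a chiral 2,2′-diamino-1,1′-binaphthyl-derived bisphosphoramide (5 mol %, the antipode that gives 5S) catalyses its γ-selective addition to 8 and gives the (5S)-hydroxy ester F10. i-Bu2AlH reduces the ester to the diol F11, and TEMPO/PhI(OAc)2 oxidises only the primary allylic alcohol to return to 11.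

**Third: step 7.** Two different O-nucleophiles must be put on one silicon in sequence, statistical bis-products are possible, and the product is hydrolytically labile. The fallback builds the second Si–O bond by dehydrogenative coupling instead of triflate displacement; it sets out from 12 and comes back at 14. Ketone 12 is silylated with i-Pr2SiHCl (Et3N, NaI, MeCN) to the distillable hydrosilyl dienol ether F12, which is joined to 11 by Rh2(O2CC3F7)4-catalysed Si–H/O–H coupling (1 mol %, CH2Cl2, rt).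

## Further compounds

F1 | step 8 | (2E,5R,6E)-8-[3-chloro-2,6-bis(methoxymethoxy)-4-methylphenyl]-5-hydroxy-3,6-dimethylocta-2,6-dienal | Cc1cc(OCOC)c(C/C=C(\C)[C@H](O)C/C(C)=C/C=O)c(OCOC)c1Cl
F2 | step 8 | (5R)-epimer of silaketal 14 | Cc1cc(OCOC)c(C/C=C(\C)[C@H](O[Si](C(C)C)(C(C)C)O/C(C=C)=C\C)C/C(C)=C/C=O)c(OCOC)c1Cl
F3 | step 8 | (5R)-epimer of cycloadduct 15 (same ring configuration) | Cc1cc(OCOC)c(C/C=C(\C)[C@H]2C[C@@]3(C)[C@H](C=O)CC=C(O[Si](C(C)C)(C(C)C)O2)[C@H]3C)c(OCOC)c1Cl
F4 | step 8 | N-tosylhydrazone of F3 | Cc1cc(OCOC)c(C/C=C(\C)[C@H]2C[C@@]3(C)[C@H](C=NNS(=O)(=O)c4ccc(C)cc4)CC=C(O[Si](C(C)C)(C(C)C)O2)[C@H]3C)c(OCOC)c1Cl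
F5 | step 8 | (5R)-epimer of 17 | Cc1cc(OCOC)c(C/C=C(\C)[C@H]2C[C@@]3(C)[C@H](C)CC=C(O[Si](C(C)C)(C(C)C)O2)[C@H]3C)c(OCOC)c1Cl
F6 | step 8 | (2S,3S,4R)-3-{(2R,3E)-5-[3-chloro-2,6-bis(methoxymethoxy)-4-methylphenyl]-2-hydroxy-3-methylpent-3-en-1-yl}-2,3,4-trimethylcyclohexan-1-one | Cc1cc(OCOC)c(C/C=C(\C)[C@H](O)C[C@@]2(C)[C@H](C)CCC(=O)[C@H]2C)c(OCOC)c1Cl
F7 | step 8 | (2S,3E)-5-[3-chloro-2,6-bis(methoxymethoxy)-4-methylphenyl]-3-methyl-1-[(1S,2S,6R)-1,2,6-trimethyl-3-oxocyclohexyl]pent-3-en-2-yl formate | Cc1cc(OCOC)c(C/C=C(\C)[C@@H](OC=O)C[C@@]2(C)[C@H](C)CCC(=O)[C@H]2C)c(OCOC)c1Cl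
F8 | step 8 | (2S,3E)-5-(3-chloro-2,6-dihydroxy-4-methylphenyl)-3-methyl-1-[(1S,2S,6R)-1,2,6-trimethyl-3-oxocyclohexyl]pent-3-en-2-yl formate | Cc1cc(O)c(C/C=C(\C)[C@@H](OC=O)C[C@@]2(C)[C@H](C)CCC(=O)[C@H]2C)c(O)c1Cl
F9 | step 6 | tert-butyl[(1-methoxy-3-methylbuta-1,3-dien-1-yl)oxy]dimethylsilane | C=C(C)C=C(OC)O[Si](C)(C)C(C)(C)C
F10 | step 6 | methyl (2E,5S,6E)-8-[3-chloro-2,6-bis(methoxymethoxy)-4-methylphenyl]-5-hydroxy-3,6-dimethylocta-2,6-dienoate | Cc1cc(OCOC)c(C/C=C(\C)[C@@H](O)C/C(C)=C/C(=O)OC)c(OCOC)c1Cl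
F11 | step 6 | (2E,5S,6E)-8-[3-chloro-2,6-bis(methoxymethoxy)-4-methylphenyl]-3,6-dimethylocta-2,6-diene-1,5-diol | Cc1cc(OCOC)c(C/C=C(\C)[C@@H](O)C/C(C)=C/CO)c(OCOC)c1Cl
F12 | step 7 | [(3Z)-penta-1,3-dien-3-yloxy]di(propan-2-yl)silane | C/C=C(\O[SiH](C(C)C)C(C)C)C=C
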